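**Plan**
- Numbering: O1, C2, C3, C3a, C4–C7, C7a; ring A is the benzo ring, ring B the dihydrofuran ring.
- Retrosynthesis: the sulfate ester, both O-benzyl groups and the C7–OMe bond (traced back through C7–I to C7–SiEt3) are cut first; ring A is then cut at C3a–C7a, C4–C5 and C6–C7 into three two-carbon units.
- Feature used: C7a–C7 hangs on O1 and C3a–C4 on C3, so O1–C2–C3 is a three-atom tether that turns these two units into a 1,6-diyne (alkynyl ether on O1, ethynyl on C3); C5–C6 with its chain is a free pent-4-ynyl ester.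
- Forward: the C2–C3 bond is made first by adding a chiral allenylzinc to O-benzylvanillin, O1 is turned into a silyl-capped alkynyl ether, and one rhodium-catalysed (2+2+2) cyclotrimerisation closes ring B and ring A together; C7–Si → C7–I → C7–OMe, sulfation and hydrogenolysis follow.
- Stereochemistry: C3 comes from an (S)-propargylic mesylate (transfer hydrogenation of an ynone) with net inversion; C2 comes from the anti-selective cyclic transition state of the allenylzinc addition. The anti pair becomes the trans C2/C3 pair and is not touched again.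

Key step: step 9

Remark: the target is drawn as the free hydrogen sulfate; sulfate monoesters are handled as sodium salts, written here in the neutral acid form, and the acid is set free at the very end by proton exchange.

**Step 1**
Reactants: 1 2-(benzyloxy)-N-methoxy-N-methylacetamide; 2 ethynyltrimethylsilane
Product: 4 1-(benzyloxy)-4-(trimethylsilyl)but-3-yn-2-one, via lithium (trimethylsilyl)acetylide 3 (not isolated)
Conditions: n-BuLi, THF, −78 °C; then 1, −78 to 0 °C; poured into cold aq NH4Cl
Reagents that add atoms: none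
Why: Weinreb ketone synthesis, in which the chelated tetrahedral adduct of the lithium acetylide survives until the quench, so the ynone should form without over-addition.

**Step 2**
Reactants: 4 1-(benzyloxy)-4-(trimethylsilyl)but-3-yn-2-one
Product: 5 (2S)-1-(benzyloxy)-4-(trimethylsilyl)but-3-yn-2-ol
Conditions: Ru[(R,R)-TsDPEN](p-cymene) (amido complex, 1 mol%), i-PrOH, rt
Reagents that add atoms: none
Why: Noyori asymmetric transfer hydrogenation of an alkynyl ketone, in which the alkynyl group takes the place of the aryl group of the usual model, so the (R,R)-ligand should set the (S)-carbinol (S because CH2OBn outranks the alkynyl carbon); the base-free catalyst spares the C–SiMe3 bond.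

**Step 3**
Reactants: 5 (2S)-1-(benzyloxy)-4-(trimethylsilyl)but-3-yn-2-ol
Product: 6 (2S)-1-(benzyloxy)-4-(trimethylsilyl)but-3-yn-2-yl methanesulfonate
Conditions: MsCl, Et3N, CH2Cl2, −78 °C; used crude
Reagents that add atoms: methanesulfonyl chloride, CS(=O)(=O)Cl
Why: O-sulfonylation of a secondary alcohol, which leaves the C–O bond and hence the configuration untouched; the low temperature should keep the propargylic mesylate from ionising.

**Step 4**
Reactants: 6 (2S)-1-(benzyloxy)-4-(trimethylsilyl)but-3-yn-2-yl methanesulfonate; 7 4-(benzyloxy)-3-methoxybenzaldehyde (O-benzylvanillin)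
Product: 9 (1S,2R)-1-[4-(benzyloxy)-3-methoxyphenyl]-2-[(benzyloxy)methyl]-4-(trimethylsilyl)but-3-yn-1-ol, via allenylzinc reagent 8 (not isolated)
Conditions: Pd(OAc)2 (5 mol%), PPh3 (5 mol%), Et2Zn (3 equiv), THF, −78 to −20 °C, aldehyde present from the start
Reagents that add atoms: none
Why: Marshall–Tamaru propargylation, in which zerovalent palladium displaces the mesylate anti (SN2'), Et2Zn transmetalates to the configurationally defined allenylzinc 8, and its cyclic SE2' addition to the aldehyde sets the CH2OBn-bearing carbon (the later C3) from the mesylate with net inversion and the carbinol carbon (the later C2) anti to it through the six-membered transition state; trapping in situ should keep the β-alkoxy zinc species from eliminating benzyloxide.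

**Step 5**
Reactants: 9 (1S,2R)-1-[4-(benzyloxy)-3-methoxyphenyl]-2-[(benzyloxy)methyl]-4-(trimethylsilyl)but-3-yn-1-ol
Product: 11 (E)-1,2-dichloroethenyl ether of 9, via potassium alkoxide 10 (not isolated)
Conditions: KH, THF, 0 °C; Cl2C=CHCl, −50 °C to rt
Reagents that add atoms: trichloroethylene, ClC=C(Cl)Cl
Why: Addition of an alkoxide to dichloroacetylene generated in the flask from trichloroethylene is the standard entry to (E)-1,2-dichlorovinyl ethers of secondary alcohols, and it touches no stereocentre.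

**Step 6**
Reactants: 11 (E)-1,2-dichloroethenyl ether of 9
Product: 14 triethyl({[(1S,2R)-1-[4-(benzyloxy)-3-methoxyphenyl]-2-[(benzyloxy)methyl]-4-(trimethylsilyl)but-3-yn-1-yl]oxy}ethynyl)silane, via chloroethynyl ether 12 (not isolated), via lithium alkoxyacetylide 13 (not isolated)
Conditions: n-BuLi (2.3 equiv), THF, −78 to −40 °C; Et3SiCl, −78 °C to rt; Et3N-deactivated silica
Reagents that add atoms: chlorotriethylsilane, CC[Si](Cl)(CC)CC
Why: Dehydrochlorination to the chloroalkyne followed by lithium–chlorine exchange gives the lithium alkoxyacetylide, which Et3SiCl silylates at carbon; the C-alkynylsilane and the benzyl ethers should be inert to n-BuLi at −78 °C.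

**Step 7**
Reactants: 14 triethyl({[(1S,2R)-1-[4-(benzyloxy)-3-methoxyphenyl]-2-[(benzyloxy)methyl]-4-(trimethylsilyl)but-3-yn-1-yl]oxy}ethynyl)silane
Product: 15 triethyl({[(1S,2R)-1-[4-(benzyloxy)-3-methoxyphenyl]-2-[(benzyloxy)methyl]but-3-yn-1-yl]oxy}ethynyl)silane
Conditions: K2CO3 (0.3 equiv), MeOH/THF, 0 °C, stopped at full conversion of 14
Reagents that add atoms: none
Why: Base-catalysed methanolysis of alkynylsilanes is much faster for SiMe3 than for SiEt3, so the C-alkyne should be freed while the bulkier silyl cap of the base-stable alkynyl ether stays.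

**Step 8**
Reactants: 16 pent-4-yn-1-ol
Product: 17 pent-4-yn-1-yl acetate
Conditions: Ac2O, pyridine, CH2Cl2, rt
Reagents that add atoms: acetic anhydride, CC(=O)OC(C)=O
Why: Acylation of a primary alcohol; the acetate keeps the hydroxyl away from the cationic catalyst and the alkynyl ether, and is cleaved without a separate step in step 11.

**Step 9**
Reactants: 15 triethyl({[(1S,2R)-1-[4-(benzyloxy)-3-methoxyphenyl]-2-[(benzyloxy)methyl]but-3-yn-1-yl]oxy}ethynyl)silane; 17 pent-4-yn-1-yl acetate
Product: 18 3-[(2S,3R)-2-[4-(benzyloxy)-3-methoxyphenyl]-3-[(benzyloxy)methyl]-7-(triethylsilyl)-2,3-dihydro-1-benzofuran-5-yl]propyl acetate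
Conditions: [Rh(cod)2]BF4 (5 mol%), rac-BINAP (5 mol%), H2 then Ar, CH2Cl2, rt; 15 added slowly to 17 (3 equiv)
Reagents that add atoms: none
Why: Monovalent rhodium, freed of cod by hydrogenation, binds both alkynes of 15 and couples them oxidatively to a rhodacyclopentadiene; 17 then inserts and reductive elimination releases the arene and the catalyst. The closest known reaction type is the cationic rhodium/BINAP cross-cyclotrimerisation of 1,6-diynes, including diynes tethered through an alkynyl ether or an ynamide, with terminal alkynes. Ring B closes in the oxidative cyclisation, where the C3a–C7a bond makes the five-membered oxacycle fused to the rhodacycle; ring A closes by insertion of 17 at the Rh–C4 end and C6–C7 reductive elimination, a formal [4+2] of the metallacycle. No stereocentre is formed: C2 and C3 are sp3 spectators on the tether and the anti pair becomes the trans-2,3 pair. The step needs regiocontrol, which the bulky SiEt3 on C7 should provide by sending the substituted carbon of 17 to the unhindered C4 so that the chain ends on C5, and cross- over homo-coupling, which slow addition of 15 to excess 17 should provide. Room temperature is needed so that the benzylic alkynyl ether does not undergo its [3,3] shift or eliminate to a ketene.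

**Step 10**
Reactants: 18 3-[(2S,3R)-2-[4-(benzyloxy)-3-methoxyphenyl]-3-[(benzyloxy)methyl]-7-(triethylsilyl)-2,3-dihydro-1-benzofuran-5-yl]propyl acetate
Product: 19 3-[(2S,3R)-2-[4-(benzyloxy)-3-methoxyphenyl]-3-[(benzyloxy)methyl]-7-iodo-2,3-dihydro-1-benzofuran-5-yl]propyl acetate
Conditions: ICl (1.05 equiv), CH2Cl2, −78 to 0 °C; aq Na2S2O3
Reagents that add atoms: iodine monochloride, ClI
Why: Electrophilic ipso-iododesilylation, in which attack at C7, ortho to O1, gives a cation stabilised by the β-silicon effect, so the C–Si bond should be replaced faster than any C–H bond of the alkoxy-substituted rings at low temperature.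

**Step 11**
Reactants: 19 3-[(2S,3R)-2-[4-(benzyloxy)-3-methoxyphenyl]-3-[(benzyloxy)methyl]-7-iodo-2,3-dihydro-1-benzofuran-5-yl]propyl acetate
Product: 20 3-[(2S,3R)-2-[4-(benzyloxy)-3-methoxyphenyl]-3-[(benzyloxy)methyl]-7-methoxy-2,3-dihydro-1-benzofuran-5-yl]propan-1-ol
Conditions: CuI (20 mol%), NaOMe, MeOH/DMF, 100 °C
Reagents that add atoms: sodium methoxide, C[O-].[Na+]
Why: Ullmann-type copper-catalysed methoxylation of an aryl iodide; the same methoxide transesterifies the acetate, and C2 and C3 carry no acidifying group and already sit in the more stable trans arrangement.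

**Step 12**
Reactants: 20 3-[(2S,3R)-2-[4-(benzyloxy)-3-methoxyphenyl]-3-[(benzyloxy)methyl]-7-methoxy-2,3-dihydro-1-benzofuran-5-yl]propan-1-ol
Product: 21 3-[(2S,3R)-2-[4-(benzyloxy)-3-methoxyphenyl]-3-[(benzyloxy)methyl]-7-methoxy-2,3-dihydro-1-benzofuran-5-yl]propyl hydrogen sulfate
Conditions: SO3·pyridine, pyridine, rt; aq NaHCO3 (sodium salt isolated)
Reagents that add atoms: sulfur trioxide–pyridine complex, O=S(=O)([O-])[n+]1ccccc1
Why: O-sulfation of the only free hydroxyl; the phenol and the C3 hydroxymethyl group are benzyl ethers, so the sulfate can only go on the propanol chain, and the exchange to the sodium salt removes pyridine before the hydrogenolysis.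

**Step 13**
Reactants: 21 3-[(2S,3R)-2-[4-(benzyloxy)-3-methoxyphenyl]-3-[(benzyloxy)methyl]-7-methoxy-2,3-dihydro-1-benzofuran-5-yl]propyl hydrogen sulfate
Product: 22 3-[(2S,3R)-2-(4-hydroxy-3-methoxyphenyl)-3-(hydroxymethyl)-7-methoxy-2,3-dihydro-1-benzofuran-5-yl]propyl hydrogen sulfate (CNP0220090.1)
Conditions: H2 (1 atm), 10% Pd/C, MeOH/EtOAc, rt; then Dowex 50W (H+ form), 0 °C
Reagents that add atoms: none
Why: Hydrogenolysis of the benzyl aryl and benzyl alkyl ethers on the neutral sodium salt, to which the sulfate monoester is inert and in which the hindered secondary C2–O1 bond of ring B should be cleaved far more slowly than the primary benzyl ethers; brief cold proton exchange then gives the acid form.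

**Compound list**
1 | 2-(benzyloxy)-N-methoxy-N-methylacetamide | CON(C)C(=O)COCc1ccccc1 | starting material
2 | ethynyltrimethylsilane | C#C[Si](C)(C)C | starting material
3 | lithium (trimethylsilyl)acetylide | [Li]C#C[Si](C)(C)C | intermediate
4 | 1-(benzyloxy)-4-(trimethylsilyl)but-3-yn-2-one | O=C(COCc1ccccc1)C#C[Si](C)(C)C | intermediate
5 | (2S)-1-(benzyloxy)-4-(trimethylsilyl)but-3-yn-2-ol | O[C@H](COCc1ccccc1)C#C[Si](C)(C)C | intermediate
6 | (2S)-1-(benzyloxy)-4-(trimethylsilyl)but-3-yn-2-yl methanesulfonate | CS(=O)(=O)O[C@H](COCc1ccccc1)C#C[Si](C)(C)C | intermediate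
7 | 4-(benzyloxy)-3-methoxybenzaldehyde (O-benzylvanillin) | COc1cc(C=O)ccc1OCc1ccccc1 | starting material
8 | ethyl[(aS)-4-(benzyloxy)-1-(trimethylsilyl)buta-1,2-dien-1-yl]zinc (P helicity) | CC[Zn]C([Si](C)(C)C)=[C@@]=C([H])COCc1ccccc1 | intermediate
9 | (1S,2R)-1-[4-(benzyloxy)-3-methoxyphenyl]-2-[(benzyloxy)methyl]-4-(trimethylsilyl)but-3-yn-1-ol | COc1cc([C@@H](O)[C@@H](COCc2ccccc2)C#C[Si](C)(C)C)ccc1OCc1ccccc1 | intermediate
10 | potassium (1S,2R)-1-[4-(benzyloxy)-3-methoxyphenyl]-2-[(benzyloxy)methyl]-4-(trimethylsilyl)but-3-yn-1-olate | COc1cc([C@@H]([O-])[C@@H](COCc2ccccc2)C#C[Si](C)(C)C)ccc1OCc1ccccc1.[K+] | intermediate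
11 | {(3R,4S)-4-[4-(benzyloxy)-3-methoxyphenyl]-3-[(benzyloxy)methyl]-4-{[(E)-1,2-dichloroethenyl]oxy}but-1-yn-1-yl}trimethylsilane | COc1cc([C@@H](O/C(Cl)=C\Cl)[C@@H](COCc2ccccc2)C#C[Si](C)(C)C)ccc1OCc1ccccc1 | intermediate
12 | {(3R,4S)-4-[4-(benzyloxy)-3-methoxyphenyl]-3-[(benzyloxy)methyl]-4-[(chloroethynyl)oxy]but-1-yn-1-yl}trimethylsilane | COc1cc([C@@H](OC#CCl)[C@@H](COCc2ccccc2)C#C[Si](C)(C)C)ccc1OCc1ccccc1 | intermediate
13 | lithium {[(1S,2R)-1-[4-(benzyloxy)-3-methoxyphenyl]-2-[(benzyloxy)methyl]-4-(trimethylsilyl)but-3-yn-1-yl]oxy}ethynide | COc1cc([C@@H](OC#C[Li])[C@@H](COCc2ccccc2)C#C[Si](C)(C)C)ccc1OCc1ccccc1 | intermediate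
14 | triethyl({[(1S,2R)-1-[4-(benzyloxy)-3-methoxyphenyl]-2-[(benzyloxy)methyl]-4-(trimethylsilyl)but-3-yn-1-yl]oxy}ethynyl)silane | COc1cc([C@@H](OC#C[Si](CC)(CC)CC)[C@@H](COCc2ccccc2)C#C[Si](C)(C)C)ccc1OCc1ccccc1 | intermediate
15 | triethyl({[(1S,2R)-1-[4-(benzyloxy)-3-methoxyphenyl]-2-[(benzyloxy)methyl]but-3-yn-1-yl]oxy}ethynyl)silane | COc1cc([C@@H](OC#C[Si](CC)(CC)CC)[C@@H](COCc2ccccc2)C#C)ccc1OCc1ccccc1 | intermediate
16 | pent-4-yn-1-ol | C#CCCCO | starting material
17 | pent-4-yn-1-yl acetate | C#CCCCOC(C)=O | intermediate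
18 | 3-[(2S,3R)-2-[4-(benzyloxy)-3-methoxyphenyl]-3-[(benzyloxy)methyl]-7-(triethylsilyl)-2,3-dihydro-1-benzofuran-5-yl]propyl acetate | COc1cc([C@H]2Oc3c([Si](CC)(CC)CC)cc(CCCOC(C)=O)cc3[C@@H]2COCc2ccccc2)ccc1OCc1ccccc1 | intermediate
19 | 3-[(2S,3R)-2-[4-(benzyloxy)-3-methoxyphenyl]-3-[(benzyloxy)methyl]-7-iodo-2,3-dihydro-1-benzofuran-5-yl]propyl acetate | COc1cc([C@H]2Oc3c(I)cc(CCCOC(C)=O)cc3[C@@H]2COCc2ccccc2)ccc1OCc1ccccc1 | intermediate
20 | 3-[(2S,3R)-2-[4-(benzyloxy)-3-methoxyphenyl]-3-[(benzyloxy)methyl]-7-methoxy-2,3-dihydro-1-benzofuran-5-yl]propan-1-ol | COc1cc([C@H]2Oc3c(OC)cc(CCCO)cc3[C@@H]2COCc2ccccc2)ccc1OCc1ccccc1 | intermediate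
21 | 3-[(2S,3R)-2-[4-(benzyloxy)-3-methoxyphenyl]-3-[(benzyloxy)methyl]-7-methoxy-2,3-dihydro-1-benzofuran-5-yl]propyl hydrogen sulfate | COc1cc([C@H]2Oc3c(OC)cc(CCCOS(=O)(=O)O)cc3[C@@H]2COCc2ccccc2)ccc1OCc1ccccc1 | intermediate
22 | 3-[(2S,3R)-2-(4-hydroxy-3-methoxyphenyl)-3-(hydroxymethyl)-7-methoxy-2,3-dihydro-1-benzofuran-5-yl]propyl hydrogen sulfate | COc1cc([C@H]2Oc3c(OC)cc(CCCOS(=O)(=O)O)cc3[C@@H]2CO)ccc1O | target

**Step count**
Total: 13 steps. Longest linear sequence: 12 steps (steps 1–7 and 9–13, from 1 to 22); step 8 is the side branch.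

**Steps most likely to fail**

Step 9. The free alkyne may insert with its chain toward C6 or trimerise on its own, and if turnover is slow the benzylic alkynyl ether may ionise or rearrange at the Lewis-acidic cationic rhodium before it is captured. The fallback makes the third alkyne intramolecular through a disposable silicon tether; it sets out from 15 and comes back at 18. Pent-4-yn-1-ol 16 is first joined to silicon (i-Pr2SiCl2, Et3N, CH2Cl2) as chloro(pent-4-yn-1-yloxy)di(propan-2-yl)silane F1. The terminal alkyne of 15 is deprotonated (n-BuLi, THF, −78 °C) to the lithium acetylide F2, which F1 silylates to the silicon-tethered triyne F3. The same rhodium catalyst at high dilution and room temperature should then close ring B, ring A and a seven-membered oxasila ring in one intramolecular event, giving the silicon-bridged tetracycle F4. In F4 the three-carbon chain can only sit on C5, and no free alkyne is left to trimerise. Bu4NF (DMF, 80 °C) should cleave the Si–O bond and protodesilylate C4 while leaving SiEt3 on C7, giving the 7-triethylsilyl propanol F5. Ac2O/pyridine returns to 18.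

Step 5. The potassium alkoxide may strip SiMe3 from the alkyne of a second molecule, or fragment by retro-propargylation, before it adds to dichloroacetylene. The fallback builds the alkynyl ether from a formate without ever forming an alkoxide; it sets out from 9 and comes back at 14. Formylation of 9 (HCO2H, DCC, DMAP, CH2Cl2) gives the formate F6. Dichloromethylenation of the formyl group (PPh3, CCl4, THF, 60 °C) gives the 2,2-dichloroethenyl ether F7, an isomer of 11. n-BuLi (2.2 equiv, −78 to −40 °C) takes F7 through 12 and 13, and Et3SiCl then gives 14.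

Step 10. If ipso attack at the hindered C7–SiEt3 is slow, ICl may iodinate C–H positions of the dialkoxyphenyl ring instead (para to its methoxy group). The fallback replaces silicon by germanium as the C7 handle; it sets out from 11 and comes back at 19. The lithium alkoxyacetylide 13, made from 11 as in step 6, is quenched with Et3GeCl to give the germyl-capped alkynyl ether F8. K2CO3/MeOH removes SiMe3 and leaves the base-stable C–Ge bond, giving the germyl diyne F9. Cyclotrimerisation with 17 under the conditions of step 9 gives the 7-triethylgermyl dihydrobenzofuran F10. N-Iodosuccinimide (DMF, rt) should then exchange germanium for iodine under neutral conditions, where aryl–germanium bonds react much faster than aryl–hydrogen bonds of alkoxyarenes, giving 19.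

**Further compounds**
F1 | step 9 | chloro(pent-4-yn-1-yloxy)di(propan-2-yl)silane | C#CCCCO[Si](Cl)(C(C)C)C(C)C
F2 | step 9 | lithium acetylide of 15 (lithium (3R,4S)-4-[4-(benzyloxy)-3-methoxyphenyl]-3-[(benzyloxy)methyl]-4-{[(triethylsilyl)ethynyl]oxy}but-1-yn-1-ide) | COc1cc([C@@H](OC#C[Si](CC)(CC)CC)[C@@H](COCc2ccccc2)C#C[Li])ccc1OCc1ccccc1
F3 | step 9 | silicon-tethered triyne: {(3R,4S)-4-[4-(benzyloxy)-3-methoxyphenyl]-3-[(benzyloxy)methyl]-4-{[(triethylsilyl)ethynyl]oxy}but-1-yn-1-yl}(pent-4-yn-1-yloxy)di(propan-2-yl)silane | COc1cc([C@@H](OC#C[Si](CC)(CC)CC)[C@@H](COCc2ccccc2)C#C[Si](C(C)C)(C(C)C)OCCCC#C)ccc1OCc1ccccc1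
F4 | step 9 | silicon-bridged tetracycle: (2S,3R)-2-[4-(benzyloxy)-3-methoxyphenyl]-3-[(benzyloxy)methyl]-7-(triethylsilyl)-2,3-dihydrobenzofuran whose C4 carries Si(i-Pr)2 joined through oxygen to the three-carbon chain on C5 (seven-membered 1,2-oxasilepine ring fused at C4–C5) | COc1cc([C@H]2Oc3c([Si](CC)(CC)CC)cc4CCCO[Si](C(C)C)(C(C)C)c4c3[C@@H]2COCc2ccccc2)ccc1OCc1ccccc1
F5 | step 9 | 3-[(2S,3R)-2-[4-(benzyloxy)-3-methoxyphenyl]-3-[(benzyloxy)methyl]-7-(triethylsilyl)-2,3-dihydro-1-benzofuran-5-yl]propan-1-ol | COc1cc([C@H]2Oc3c([Si](CC)(CC)CC)cc(CCCO)cc3[C@@H]2COCc2ccccc2)ccc1OCc1ccccc1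
F6 | step 5 | (1S,2R)-1-[4-(benzyloxy)-3-methoxyphenyl]-2-[(benzyloxy)methyl]-4-(trimethylsilyl)but-3-yn-1-yl formate | COc1cc([C@@H](OC=O)[C@@H](COCc2ccccc2)C#C[Si](C)(C)C)ccc1OCc1ccccc1
F7 | step 5 | {(3R,4S)-4-[4-(benzyloxy)-3-methoxyphenyl]-3-[(benzyloxy)methyl]-4-[(2,2-dichloroethenyl)oxy]but-1-yn-1-yl}trimethylsilane | COc1cc([C@@H](OC=C(Cl)Cl)[C@@H](COCc2ccccc2)C#C[Si](C)(C)C)ccc1OCc1ccccc1
F8 | step 10 | triethyl({[(1S,2R)-1-[4-(benzyloxy)-3-methoxyphenyl]-2-[(benzyloxy)methyl]-4-(trimethylsilyl)but-3-yn-1-yl]oxy}ethynyl)germane | COc1cc([C@@H](OC#C[Ge](CC)(CC)CC)[C@@H](COCc2ccccc2)C#C[Si](C)(C)C)ccc1OCc1ccccc1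
F9 | step 10 | triethyl({[(1S,2R)-1-[4-(benzyloxy)-3-methoxyphenyl]-2-[(benzyloxy)methyl]but-3-yn-1-yl]oxy}ethynyl)germane | COc1cc([C@@H](OC#C[Ge](CC)(CC)CC)[C@@H](COCc2ccccc2)C#C)ccc1OCc1ccccc1
F10 | step 10 | 3-[(2S,3R)-2-[4-(benzyloxy)-3-methoxyphenyl]-3-[(benzyloxy)methyl]-7-(triethylgermyl)-2,3-dihydro-1-benzofuran-5-yl]propyl acetate | COc1cc([C@H]2Oc3c([Ge](CC)(CC)CC)cc(CCCOC(C)=O)cc3[C@@H]2COCc2ccccc2)ccc1OCc1ccccc1
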